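**Retrosynthetic overview**
1. Target 11 is ring A (2,6-dihydroxy-4-methoxyacetophenone) joined through CH2 to ring B (acetylfilicinic acid). The CH2–ring B bond is cut: Michael addition of β-triketone 6 to the o-quinone methide 10 of ring A.
2. Quinone methide 10 comes from Mannich salt 8, made from phenol 3 and (CH2=NMe2)I (CH2–ring A bond by Mannich reaction).
3. Phenol 3 comes from phloroacetophenone 1 by selective 4-O-methylation; triketone 6 comes from 1 by dearomatising C,C-dimethylation.
4. No ring is built: both six-membered rings come from 1. Ring B is dearomatised in step 2; ring A stays aromatic.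

Assumption: the SMILES holds no stereocentre, so the target is achiral (there is no enantiomer to choose) and is made as the drawn enol tautomer.

**Route**

Step 1
Reactants: 1 2',4',6'-trihydroxyacetophenone (phloroacetophenone, dried); 2 dimethyl sulfate
Product: 3 2',6'-dihydroxy-4'-methoxyacetophenone
Conditions: Me2SO4 (1.0 equiv), K2CO3 (1.05 equiv), acetone, reflux, 6 h
Reagents that add atoms: dimethyl sulfate (2), COS(=O)(=O)OC
Why: Williamson O-methylation in which the 4-OH, the only hydroxyl not hydrogen-bonded to the acetyl carbonyl, is the most acidic and most nucleophilic and so is methylated first by one equivalent of Me2SO4; no stereocentre is formed.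

Step 2
Reactants: 1 2',4',6'-trihydroxyacetophenone; 4 iodomethane
Product: 6 acetylfilicinic acid (2-acetyl-3,5-dihydroxy-4,4-dimethylcyclohexa-2,5-dien-1-one), via 3-methylphloroacetophenone 5 (not isolated)
Conditions: NaOMe (3.0 equiv), MeI (2.3 equiv), MeOH, 0 °C → rt, 16 h; then 1 M HCl
Reagents that add atoms: iodomethane (4), CI
Why: Dearomatising double C-alkylation of the phloroglucinolate (enolate C-methylation) in which the second methyl enters the already methylated, more electron-rich carbon, and the stabilised mono-enolate of the gem-dimethyl triketone resists a third methylation when base is limited to three equivalents; the quaternary carbon carries two identical methyls, so no stereocentre arises.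

Step 3
Reactants: 3 2',6'-dihydroxy-4'-methoxyacetophenone (1.1 equiv); 7 N,N-dimethylmethyleneiminium iodide (Eschenmoser's salt)
Product: 8 (3-acetyl-2,4-dihydroxy-6-methoxybenzyl)dimethylammonium iodide
Conditions: (CH2=NMe2)I (1.0 equiv), MeCN, 0 °C → rt, 12 h; filter, wash with Et2O
Reagents that add atoms: N,N-dimethylmethyleneiminium iodide (7), C=[N+](C)C.[I-]
Why: Mannich reaction (aromatic aminomethylation) of electron-rich ring A at one of its two equivalent free positions with the preformed iminium ion, the product separating as its hydroiodide whose ammonium group deactivates the ring against a second aminomethylation; no stereocentre is formed.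

Step 4
Reactants: 8 (3-acetyl-2,4-dihydroxy-6-methoxybenzyl)dimethylammonium iodide; 6 acetylfilicinic acid (1.5 equiv)
Product: 11 target CNP0224819.0 (2-acetyl-6-[(3-acetyl-2,4-dihydroxy-6-methoxyphenyl)methyl]-3,5-dihydroxy-4,4-dimethylcyclohexa-2,5-dien-1-one), via free Mannich base 9 (not isolated), via o-quinone methide 10 (not isolated)
Conditions: NaOAc (2.5 equiv), DMF, N2, rt → 60 °C, 4 h; then cold 1 M HCl, EtOAc
Reagents that add atoms: none
Why: NaOAc frees the Mannich base, which loses Me2NH to give the o-quinone methide, and the soft enolate of β-triketone 6 adds through its only free ring carbon to the exocyclic methylene in an intermolecular Michael addition that re-aromatises ring A; the new CH2 bridge is not a stereocentre.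

**Compound list**
1 | 2',4',6'-trihydroxyacetophenone (phloroacetophenone) | CC(=O)c1c(O)cc(O)cc1O | starting material
2 | dimethyl sulfate | COS(=O)(=O)OC | starting material
3 | 2',6'-dihydroxy-4'-methoxyacetophenone | COc1cc(O)c(C(C)=O)c(O)c1 | intermediate
4 | iodomethane | CI | starting material
5 | 2',4',6'-trihydroxy-3'-methylacetophenone (3-methylphloroacetophenone, formed in the flask) | CC(=O)c1c(O)cc(O)c(C)c1O | intermediate
6 | acetylfilicinic acid (2-acetyl-3,5-dihydroxy-4,4-dimethylcyclohexa-2,5-dien-1-one) | CC(=O)C1=C(O)C(C)(C)C(O)=CC1=O | intermediate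
7 | N,N-dimethylmethyleneiminium iodide (Eschenmoser's salt) | C=[N+](C)C.[I-] | starting material
8 | (3-acetyl-2,4-dihydroxy-6-methoxybenzyl)dimethylammonium iodide | COc1cc(O)c(C(C)=O)c(O)c1C[NH+](C)C.[I-] | intermediate
9 | 3'-[(dimethylamino)methyl]-2',6'-dihydroxy-4'-methoxyacetophenone (free Mannich base, formed in the flask) | COc1cc(O)c(C(C)=O)c(O)c1CN(C)C | intermediate
10 | 2-acetyl-3-hydroxy-5-methoxy-6-methylidenecyclohexa-2,4-dien-1-one (o-quinone methide, formed in the flask) | C=C1C(=O)C(C(C)=O)=C(O)C=C1OC | intermediate
11 | 2-acetyl-6-[(3-acetyl-2,4-dihydroxy-6-methoxyphenyl)methyl]-3,5-dihydroxy-4,4-dimethylcyclohexa-2,5-dien-1-one (CNP0224819.0) | COc1cc(O)c(C(C)=O)c(O)c1CC1=C(O)C(C)(C)C(O)=C(C(C)=O)C1=O | target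

**Totals**
Total steps: 4. Longest linear sequence: 3 steps (1 → 3 → 8 → 11; steps 1, 3, 4). The second branch (1 → 6) is one step and joins at step 4.

**Steps most likely to fail, with fallbacks**

Step 2 (C,C-dimethylation; mixtures of mono-, 3,5-di-, tri- and tetramethylated products are the danger). The fallback sets out from 1 and comes back at 6, and uses a second acetyl group to block the ring position that must stay free. Friedel–Crafts acetylation of 1 (Ac2O, BF3·OEt2, 80 °C) gives 2,4-diacetylphloroglucinol F2, which has a single free ring carbon. Treatment with NaOMe/MeI in MeOH can then only gem-dimethylate that carbon, giving diacetylfilicinic acid F3. Hot 80 % aqueous H2SO4 (80 °C) removes both acetyl groups by retro-Claisen cleavage to give filicinic acid F4. Mono-C-acetylation of F4 (Ac2O, BF3·OEt2) returns 6; the strongly acidic triketone product is deactivated toward a second acylation.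

Step 4 (quinone methide coupling; homodimer of ring A, slow elimination, or base-induced scrambling of the methylene bridge are the dangers). The fallback sets out from 6 (with 3 as partner) and comes back at 11 with the roles of donor and acceptor reversed. Triketone 6 has only one reactive carbon and gives, with (CH2=NMe2)I in MeCN at rt, 2-acetyl-6-[(dimethylamino)methyl]-3,5-dihydroxy-4,4-dimethylcyclohexa-2,5-dien-1-one hydroiodide F5. Adding F5 in portions to 3 (3 equiv, excess recovered) and NaOAc in DMF releases 2-acetyl-3-hydroxy-4,4-dimethyl-6-methylidenecyclohex-2-ene-1,5-dione F6 in the flask. Ring A of 3 captures F6 at a free position ortho to hydroxyl (Michael-type phenol C-alkylation) to give 11.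

Step 1 (mono-O-methylation; over-methylation to the 4,6-dimethyl ether and unreacted 1 are the dangers). The fallback sets out from 1 and comes back at 3, replacing selective alkylation by exhaustive alkylation followed by directed dealkylation. Excess Me2SO4/K2CO3 in refluxing acetone gives 2',4',6'-trimethoxyacetophenone F1. AlCl3 (4 equiv, chlorobenzene, 90 °C) then cleaves only the two methoxy groups ortho to the carbonyl through chelation, leaving the 4-methoxy group and returning 3.

**Further compounds**
F1 | step 1 | 2',4',6'-trimethoxyacetophenone | COc1cc(OC)c(C(C)=O)c(OC)c1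
F2 | step 2 | 2,4-diacetylphloroglucinol | CC(=O)c1c(O)cc(O)c(C(C)=O)c1O
F3 | step 2 | diacetylfilicinic acid (2,4-diacetyl-3,5-dihydroxy-6,6-dimethylcyclohexa-2,4-dien-1-one) | CC(=O)C1=C(O)C(C(C)=O)=C(O)C(C)(C)C1=O
F4 | step 2 | filicinic acid (3,5-dihydroxy-4,4-dimethylcyclohexa-2,5-dien-1-one) | CC1(C)C(O)=CC(=O)C=C1O
F5 | step 4 | 2-acetyl-6-[(dimethylamino)methyl]-3,5-dihydroxy-4,4-dimethylcyclohexa-2,5-dien-1-one hydroiodide | CC(=O)C1=C(O)C(C)(C)C(O)=C(C[NH+](C)C)C1=O.[I-]
F6 | step 4 | 2-acetyl-3-hydroxy-4,4-dimethyl-6-methylidenecyclohex-2-ene-1,5-dione | CC(=O)C1=C(O)C(C)(C)C(=O)C(=C)C1=O
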